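Ring C of this 6-(1-methylpiperidin-2-yl)naringenin is disconnected at O1–C2 and C3–C4. The O1–C8a–C4a–C4 array on ring A is a latent ortho-quinone methide, and C2–C3 with ring B is a 4-oxystyrene. A chiral Brønsted acid-mediated [4+2] cycloaddition of a salicylaldehyde-derived 4-methoxy quinone methide with 4-benzyloxystyrene therefore closes ring C, forms both bonds and sets C2 in one operation; the C4 ether is later oxidised to the ketone. The precursor is a salicylaldehyde whose only free phenol becomes O1, with O5 and O7 benzylated and the (S)-N-Boc-piperidine, made by sulfinimine chemistry, already installed between them.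

Key step: step 7

Assumption: the phosphoric acid enantiomer that leads to the (2S,4S) series in step 7 has to be found by trial. Flavanone numbering is used (O1, C2–C4, C4a, C5–C8, C8a; ring A benzo, ring B aryl, ring C pyranone).

Step 1
Reactants: 1 2,4,6-trihydroxybenzaldehyde
Product: 2 2,6-dihydroxy-4-(methoxymethoxy)benzaldehyde
Conditions: MOMCl (1.0 equiv), K2CO3 (1.0 equiv), acetone, 0 °C
Reagents that add atoms: chloromethyl methyl ether (MOMCl), COCCl
Why: Williamson etherification; the 4-OH is the most acidic hydroxyl and the only one not hydrogen-bonded to the formyl oxygen, so one equivalent of weak base and MOMCl should alkylate it preferentially.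

Step 2
Reactants: 2 2,6-dihydroxy-4-(methoxymethoxy)benzaldehyde
Product: 3 2,6-bis(benzyloxy)-4-(methoxymethoxy)benzaldehyde
Conditions: BnBr (2.5 equiv), K2CO3 (3 equiv), n-Bu4NI (cat.), DMF, 60 °C
Reagents that add atoms: benzyl bromide, BrCc1ccccc1
Why: Williamson etherification of the two chelated ortho hydroxyls, which needs the dipolar solvent and warming, while the MOM acetal and the aldehyde are inert to carbonate.

Step 3
Reactants: 3 2,6-bis(benzyloxy)-4-(methoxymethoxy)benzaldehyde; 4 (R)-2-methylpropane-2-sulfinamide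
Product: 5 (R)-N-[(E)-[2,6-bis(benzyloxy)-4-(methoxymethoxy)phenyl]methylidene]-2-methylpropane-2-sulfinamide
Conditions: Ti(OEt)4 (2 equiv), THF, 65 °C
Reagents that add atoms: none
Why: Ellman condensation; Ti(OEt)4 activates the hindered, electron-rich aldehyde and takes up the water, and the aldimine should form as the (E)-isomer with the sulfur centre untouched.

Step 4
Reactants: 5 (R)-N-[(E)-[2,6-bis(benzyloxy)-4-(methoxymethoxy)phenyl]methylidene]-2-methylpropane-2-sulfinamide; 6 1-bromo-4-chlorobutane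
Product: 9 (2S)-2-[2,6-bis(benzyloxy)-4-(methoxymethoxy)phenyl]-1-[(R)-2-methylpropane-2-sulfinyl]piperidine, via 4-chlorobutylmagnesium bromide 7 (not isolated), via chloropentyl sulfinamide magnesium salt 8 (not isolated)
Conditions: 6, Mg, Et2O, 0 °C → rt; added to 5, toluene, −40 °C → rt; then KOt-Bu, THF, 0 → 50 °C
Reagents that add atoms: none
Why: Grignard addition to an N-tert-butanesulfinyl aldimine in a non-coordinating medium should run through a six-membered chair transition state (Mg on the sulfinyl oxygen, tert-butyl equatorial) that delivers the alkyl group to the Si face of the (R)-sulfinyl (E)-aryl aldimine and so sets the (S)-carbon centre, after which the potassium sulfinamide closes the piperidine by 6-exo-tet displacement of the primary chloride.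

Step 5
Reactants: 9 (2S)-2-[2,6-bis(benzyloxy)-4-(methoxymethoxy)phenyl]-1-[(R)-2-methylpropane-2-sulfinyl]piperidine
Product: 11 tert-butyl (2S)-2-[2,6-bis(benzyloxy)-4-hydroxyphenyl]piperidine-1-carboxylate, via amine hydrochloride 10 (not isolated)
Conditions: HCl (4 M in dioxane), MeOH, 0 °C → rt; evaporate; then Boc2O (1.05 equiv), NaHCO3, THF/H2O, rt
Reagents that add atoms: di-tert-butyl dicarbonate (Boc2O), CC(C)(C)OC(=O)OC(=O)OC(C)(C)C
Why: Acid methanolysis should remove the N-sulfinyl group and the aryl MOM acetal together while the benzyl ethers stay, and carbamate formation under bicarbonate takes the more nucleophilic secondary amine and leaves the phenol free, without involving the stereocentre.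

Step 6
Reactants: 11 tert-butyl (2S)-2-[2,6-bis(benzyloxy)-4-hydroxyphenyl]piperidine-1-carboxylate
Product: 12 tert-butyl (2S)-2-[2,6-bis(benzyloxy)-3-formyl-4-hydroxyphenyl]piperidine-1-carboxylate
Conditions: MgCl2, Et3N, (CH2O)n, MeCN, 80 °C
Reagents that add atoms: paraformaldehyde (as formaldehyde), C=O
Why: Casnati–Skattebøl ortho-formylation, in which the magnesium phenoxide directs formaldehyde to the ortho carbon and a second formaldehyde oxidises the hydroxymethyl intermediate by hydride transfer; the para position is occupied and the two ortho positions are constitutionally equivalent, so only one aldehyde can form, and Boc and benzyl groups are inert.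

Step 7
Reactants: 12 tert-butyl (2S)-2-[2,6-bis(benzyloxy)-3-formyl-4-hydroxyphenyl]piperidine-1-carboxylate; 13 trimethyl orthoformate; 14 4-(benzyloxy)styrene
Product: 17 tert-butyl (2S)-2-[(2S,4S)-5,7-bis(benzyloxy)-2-[4-(benzyloxy)phenyl]-4-methoxy-3,4-dihydro-2H-chromen-6-yl]piperidine-1-carboxylate (2,4-cis), via dimethyl acetal 15 (not isolated), via methoxy ortho-quinone methide 16 (not isolated)
Conditions: 13 (2 equiv), 14 (2 equiv), 3,3'-bis(2,4,6-triisopropylphenyl)-1,1'-binaphthyl-2,2'-diyl hydrogen phosphate (10 mol%, the enantiomer found by trial to give 17), 5 Å MS, CH2Cl2, 0 °C → rt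
Reagents that add atoms: none
Why: The phosphoric acid catalyses acetalisation of the aldehyde by the orthoformate and then ionises acetal 15, so that loss of methanol gives the 4-methoxy ortho-quinone methide 16 (or its O-protonated oxocarbenium form) hydrogen-bonded to the chiral phosphate. Its electron-poor C4=C4a–C8a=O1 heterodiene then takes up the electron-rich styrene 14 in an inverse-electron-demand oxa-[4+2] cycloaddition; the closest known reactions are the acid-mediated three-component union of salicylaldehydes, orthoformates and styrenes to 2-aryl-4-alkoxychromans and the chiral phosphoric acid-catalysed [4+2] reactions of ortho-quinone methides made in situ. Ring C is closed by the cycloaddition itself, a strongly asynchronous six-membered annulation in which C3–C4 bonding runs ahead of O1–C2 bonding, in the limit a benzylic cation captured by the ring A oxygen. The phosphate ion pair shields one face of C4 and so fixes C4, and the endo-type approach that places aryl and methoxy cis relays this to C2, so catalyst control at C4 together with cis selectivity defines (2S). Regiochemistry is secured by the para-benzyloxy group of 14, which puts the developing positive charge on its benzylic carbon (aryl at C2), and by the substrate offering only one free phenol next to the formyl group, so that only the quinone methide leading to the 6-piperidinyl series can form. Because the (S)-piperidine centre is already present, a C2 epimer is a diastereomer and can be removed by chromatography at ketone 19.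

Step 8
Reactants: 17 tert-butyl (2S)-2-[(2S,4S)-5,7-bis(benzyloxy)-2-[4-(benzyloxy)phenyl]-4-methoxy-3,4-dihydro-2H-chromen-6-yl]piperidine-1-carboxylate
Product: 18 tert-butyl (2S)-2-[(2S)-5,7-bis(benzyloxy)-2-[4-(benzyloxy)phenyl]-4-hydroxy-3,4-dihydro-2H-chromen-6-yl]piperidine-1-carboxylate (either C4 configuration)
Conditions: TsOH·H2O (5 mol%), THF/H2O (4:1), 0 °C → rt
Reagents that add atoms: water, O
Why: Acid-catalysed SN1 solvolysis at C4, in which the cation stabilised by O1, O5 and O7 is trapped by the large excess of water; the C4 configuration is irrelevant, and C2 and the Boc group should not respond to acid this mild.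

Step 9
Reactants: 18 tert-butyl (2S)-2-[(2S)-5,7-bis(benzyloxy)-2-[4-(benzyloxy)phenyl]-4-hydroxy-3,4-dihydro-2H-chromen-6-yl]piperidine-1-carboxylate
Product: 19 tert-butyl (2S)-2-[(2S)-5,7-bis(benzyloxy)-2-[4-(benzyloxy)phenyl]-4-oxo-3,4-dihydro-2H-chromen-6-yl]piperidine-1-carboxylate
Conditions: Dess–Martin periodinane (1.3 equiv), pyridine, CH2Cl2, 0 °C → rt
Reagents that add atoms: none
Why: Dess–Martin oxidation of the secondary benzylic alcohol to the aryl ketone under buffered conditions, in which both C4 epimers converge on one ketone and C2 is untouched.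

Step 10
Reactants: 19 tert-butyl (2S)-2-[(2S)-5,7-bis(benzyloxy)-2-[4-(benzyloxy)phenyl]-4-oxo-3,4-dihydro-2H-chromen-6-yl]piperidine-1-carboxylate
Product: 21 (2S)-5,7-bis(benzyloxy)-2-[4-(benzyloxy)phenyl]-6-[(2S)-1-methylpiperidin-2-yl]-2,3-dihydro-4H-chromen-4-one, via secondary amine trifluoroacetate 20 (not isolated)
Conditions: TFA, CH2Cl2, 0 °C → rt; evaporate; then 37% aq. HCHO, NaBH(OAc)3, Et3N, ClCH2CH2Cl, rt
Reagents that add atoms: formaldehyde, C=O
Why: Acidolysis of the Boc carbamate followed by reductive amination, in which NaBH(OAc)3 reduces the formaldehyde-derived iminium ion but not the hindered aryl ketone; the two substituted ortho positions preclude a Pictet–Spengler-type closure, and the ketone-deactivated ring A should keep the benzylic C–N bond from ionising in TFA.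

Step 11
Reactants: 21 (2S)-5,7-bis(benzyloxy)-2-[4-(benzyloxy)phenyl]-6-[(2S)-1-methylpiperidin-2-yl]-2,3-dihydro-4H-chromen-4-one
Product: 22 (2S)-5,7-dihydroxy-2-(4-hydroxyphenyl)-6-[(2S)-1-methylpiperidin-2-yl]-2,3-dihydro-4H-chromen-4-one
Conditions: H2 (1 atm), 10% Pd/C, EtOAc/MeOH (1:1), rt; product kept at or below rt
Reagents that add atoms: none
Why: Catalytic hydrogenolysis of the three aryl benzyl ethers under neutral conditions at room temperature, which should leave the chromanone carbonyl, the C2–O1 bond and the hindered ring C–N bond intact and touches neither stereocentre.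

Compound list
1 | 2,4,6-trihydroxybenzaldehyde | O=Cc1c(O)cc(O)cc1O | starting material
2 | 2,6-dihydroxy-4-(methoxymethoxy)benzaldehyde | O=Cc1c(O)cc(OCOC)cc1O | intermediate
3 | 2,6-bis(benzyloxy)-4-(methoxymethoxy)benzaldehyde | O=Cc1c(OCc2ccccc2)cc(OCOC)cc1OCc1ccccc1 | intermediate
4 | (R)-2-methylpropane-2-sulfinamide | CC(C)(C)[S@@](=O)N | starting material
5 | (R)-N-[(E)-[2,6-bis(benzyloxy)-4-(methoxymethoxy)phenyl]methylidene]-2-methylpropane-2-sulfinamide | CC(C)(C)[S@@](=O)/N=C/c1c(OCc2ccccc2)cc(OCOC)cc1OCc1ccccc1 | intermediate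
6 | 1-bromo-4-chlorobutane | ClCCCCBr | starting material
7 | 4-chlorobutylmagnesium bromide | ClCCCC[Mg]Br | intermediate
8 | (R)-N-[(1S)-1-[2,6-bis(benzyloxy)-4-(methoxymethoxy)phenyl]-5-chloropentyl]-2-methylpropane-2-sulfinamide (present as its N-magnesium salt) | CC(C)(C)[S@@](=O)N[C@@H](CCCCCl)c1c(OCc2ccccc2)cc(OCOC)cc1OCc1ccccc1 | intermediate
9 | (2S)-2-[2,6-bis(benzyloxy)-4-(methoxymethoxy)phenyl]-1-[(R)-2-methylpropane-2-sulfinyl]piperidine | CC(C)(C)[S@@](=O)N1CCCC[C@H]1c1c(OCc2ccccc2)cc(OCOC)cc1OCc1ccccc1 | intermediate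
10 | 3,5-bis(benzyloxy)-4-[(2S)-piperidin-2-yl]phenol (formed as its hydrochloride) | N1CCCC[C@H]1c1c(OCc2ccccc2)cc(O)cc1OCc1ccccc1 | intermediate
11 | tert-butyl (2S)-2-[2,6-bis(benzyloxy)-4-hydroxyphenyl]piperidine-1-carboxylate | CC(C)(C)OC(=O)N1CCCC[C@H]1c1c(OCc2ccccc2)cc(O)cc1OCc1ccccc1 | intermediate
12 | tert-butyl (2S)-2-[2,6-bis(benzyloxy)-3-formyl-4-hydroxyphenyl]piperidine-1-carboxylate | CC(C)(C)OC(=O)N1CCCC[C@H]1c1c(OCc2ccccc2)cc(O)c(C=O)c1OCc1ccccc1 | intermediate
13 | trimethyl orthoformate | COC(OC)OC | starting material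
14 | 4-(benzyloxy)styrene | C=Cc1ccc(OCc2ccccc2)cc1 | starting material
15 | tert-butyl (2S)-2-[2,6-bis(benzyloxy)-3-(dimethoxymethyl)-4-hydroxyphenyl]piperidine-1-carboxylate | CC(C)(C)OC(=O)N1CCCC[C@H]1c1c(OCc2ccccc2)cc(O)c(C(OC)OC)c1OCc1ccccc1 | intermediate
16 | tert-butyl (2S)-2-[2,6-bis(benzyloxy)-3-(methoxymethylidene)-4-oxocyclohexa-1,5-dien-1-yl]piperidine-1-carboxylate (alkene geometry not defined) | CC(C)(C)OC(=O)N1CCCC[C@H]1C1=C(OCc2ccccc2)C(=COC)C(=O)C=C1OCc1ccccc1 | intermediate
17 | tert-butyl (2S)-2-[(2S,4S)-5,7-bis(benzyloxy)-2-[4-(benzyloxy)phenyl]-4-methoxy-3,4-dihydro-2H-chromen-6-yl]piperidine-1-carboxylate | CC(C)(C)OC(=O)N1CCCC[C@H]1c1c(OCc3ccccc3)cc2c(c1OCc1ccccc1)[C@@H](OC)C[C@@H](c1ccc(OCc3ccccc3)cc1)O2 | intermediate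
18 | tert-butyl (2S)-2-[(2S)-5,7-bis(benzyloxy)-2-[4-(benzyloxy)phenyl]-4-hydroxy-3,4-dihydro-2H-chromen-6-yl]piperidine-1-carboxylate | CC(C)(C)OC(=O)N1CCCC[C@H]1c1c(OCc3ccccc3)cc2c(c1OCc1ccccc1)C(O)C[C@@H](c1ccc(OCc3ccccc3)cc1)O2 | intermediate
19 | tert-butyl (2S)-2-[(2S)-5,7-bis(benzyloxy)-2-[4-(benzyloxy)phenyl]-4-oxo-3,4-dihydro-2H-chromen-6-yl]piperidine-1-carboxylate | CC(C)(C)OC(=O)N1CCCC[C@H]1c1c(OCc3ccccc3)cc2c(c1OCc1ccccc1)C(=O)C[C@@H](c1ccc(OCc3ccccc3)cc1)O2 | intermediate
20 | (2S)-5,7-bis(benzyloxy)-2-[4-(benzyloxy)phenyl]-6-[(2S)-piperidin-2-yl]-2,3-dihydro-4H-chromen-4-one (formed as its trifluoroacetate) | N1CCCC[C@H]1c1c(OCc3ccccc3)cc2c(c1OCc1ccccc1)C(=O)C[C@@H](c1ccc(OCc3ccccc3)cc1)O2 | intermediate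
21 | (2S)-5,7-bis(benzyloxy)-2-[4-(benzyloxy)phenyl]-6-[(2S)-1-methylpiperidin-2-yl]-2,3-dihydro-4H-chromen-4-one | CN1CCCC[C@H]1c1c(OCc3ccccc3)cc2c(c1OCc1ccccc1)C(=O)C[C@@H](c1ccc(OCc3ccccc3)cc1)O2 | intermediate
22 | (2S)-5,7-dihydroxy-2-(4-hydroxyphenyl)-6-[(2S)-1-methylpiperidin-2-yl]-2,3-dihydro-4H-chromen-4-one | CN1CCCC[C@H]1c1c(O)cc2c(c1O)C(=O)C[C@@H](c1ccc(O)cc1)O2 | target

Total step count: 11. Longest linear sequence: 11 steps (1 → 22).

Steps most likely to fail

Step 7. The chiral acid may discriminate poorly between the faces of C4, the cis relay to C2 may erode, so weak an acid may ionise the acetal incompletely, and the styrene may oligomerise. The fallback is the classical chalcone route, which sets out from 12 and comes back at 19.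
- Addition of MeMgBr (3 equiv, THF, 0 °C) to the formyl group should give tert-butyl (2S)-2-[2,6-bis(benzyloxy)-4-hydroxy-3-(1-hydroxyethyl)phenyl]piperidine-1-carboxylate F1.
- MnO2 (CH2Cl2, rt) should oxidise the benzylic alcohol to tert-butyl (2S)-2-[3-acetyl-2,6-bis(benzyloxy)-4-hydroxyphenyl]piperidine-1-carboxylate F2.
- Claisen–Schmidt condensation with 4-(benzyloxy)benzaldehyde (KOH, EtOH, rt) should give the chalcone tert-butyl (2S)-2-{2,6-bis(benzyloxy)-3-[(2E)-3-(4-benzyloxyphenyl)prop-2-enoyl]-4-hydroxyphenyl}piperidine-1-carboxylate F3.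
- NaOAc in refluxing EtOH should effect the oxa-Michael ring closure to the flavanone as both C2 epimers, 19 and tert-butyl (2S)-2-[(2R)-5,7-bis(benzyloxy)-2-[4-(benzyloxy)phenyl]-4-oxo-3,4-dihydro-2H-chromen-6-yl]piperidine-1-carboxylate F4.
- The two are diastereomers because of the fixed piperidine centre, so they should be separable by chromatography, and F4 can be returned to the equilibrium through F3 under the same conditions.

Step 4. The functionalised primary alkyl Grignard reagent may add slowly to the doubly ortho-substituted, electron-rich aldimine, facial selectivity may erode if an ortho benzyloxy oxygen chelates magnesium, and the reagent may consume itself by Wurtz-type coupling. The fallback is an allylation and ring-closing metathesis sequence, which sets out from 5 and comes back at 9.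
- Indium-mediated Barbier allylation (allyl bromide, In powder, THF, 60 °C) is fast with aryl sulfinimines and is expected to use the same Si face through the analogous chair transition state, giving (R)-N-[(1S)-1-[2,6-bis(benzyloxy)-4-(methoxymethoxy)phenyl]but-3-en-1-yl]-2-methylpropane-2-sulfinamide F5.
- N-Allylation (NaH, allyl bromide, DMF, 0 °C) should give (R)-N-[(1S)-1-[2,6-bis(benzyloxy)-4-(methoxymethoxy)phenyl]but-3-en-1-yl]-2-methyl-N-(prop-2-en-1-yl)propane-2-sulfinamide F6.
- Ring-closing metathesis (second-generation Grubbs catalyst, CH2Cl2, 40 °C) with loss of ethene should give (2S)-2-[2,6-bis(benzyloxy)-4-(methoxymethoxy)phenyl]-1-[(R)-2-methylpropane-2-sulfinyl]-1,2,3,6-tetrahydropyridine F7.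
- Diimide reduction (2-nitrobenzenesulfonohydrazide, Et3N, CH2Cl2, rt) should saturate the ring alkene without touching the benzyl ethers and return 9.

Step 8. On acid treatment the C4 cation may lose a proton to give the flav-3-ene, or alkylate the electron-rich ring A of a second molecule, instead of being captured by water. The fallback is oxidative instead of hydrolytic cleavage; it sets out from 17 and comes back at 19, bypassing 18.
- DDQ (1.5 equiv) in CH2Cl2/H2O (10:1), 0 °C → rt, should abstract the doubly activated C4 hydride.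
- Water should add to the resulting oxocarbenium ion to give the hemiketal tert-butyl (2S)-2-[(2S)-5,7-bis(benzyloxy)-2-[4-(benzyloxy)phenyl]-4-hydroxy-4-methoxy-3,4-dihydro-2H-chromen-6-yl]piperidine-1-carboxylate F8.
- F8 should collapse with loss of methanol to ketone 19.

Further compounds
F1 | step 7 | tert-butyl (2S)-2-[2,6-bis(benzyloxy)-4-hydroxy-3-(1-hydroxyethyl)phenyl]piperidine-1-carboxylate | CC(C)(C)OC(=O)N1CCCC[C@H]1c1c(OCc2ccccc2)cc(O)c(C(C)O)c1OCc1ccccc1
F2 | step 7 | tert-butyl (2S)-2-[3-acetyl-2,6-bis(benzyloxy)-4-hydroxyphenyl]piperidine-1-carboxylate | CC(C)(C)OC(=O)N1CCCC[C@H]1c1c(OCc2ccccc2)cc(O)c(C(C)=O)c1OCc1ccccc1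
F3 | step 7 | tert-butyl (2S)-2-{2,6-bis(benzyloxy)-3-[(2E)-3-(4-benzyloxyphenyl)prop-2-enoyl]-4-hydroxyphenyl}piperidine-1-carboxylate | CC(C)(C)OC(=O)N1CCCC[C@H]1c1c(OCc2ccccc2)cc(O)c(C(=O)/C=C/c2ccc(OCc3ccccc3)cc2)c1OCc1ccccc1
F4 | step 7 | tert-butyl (2S)-2-[(2R)-5,7-bis(benzyloxy)-2-[4-(benzyloxy)phenyl]-4-oxo-3,4-dihydro-2H-chromen-6-yl]piperidine-1-carboxylate | CC(C)(C)OC(=O)N1CCCC[C@H]1c1c(OCc3ccccc3)cc2c(c1OCc1ccccc1)C(=O)C[C@H](c1ccc(OCc3ccccc3)cc1)O2
F5 | step 4 | (R)-N-[(1S)-1-[2,6-bis(benzyloxy)-4-(methoxymethoxy)phenyl]but-3-en-1-yl]-2-methylpropane-2-sulfinamide | CC(C)(C)[S@@](=O)N[C@@H](CC=C)c1c(OCc2ccccc2)cc(OCOC)cc1OCc1ccccc1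
F6 | step 4 | (R)-N-[(1S)-1-[2,6-bis(benzyloxy)-4-(methoxymethoxy)phenyl]but-3-en-1-yl]-2-methyl-N-(prop-2-en-1-yl)propane-2-sulfinamide | CC(C)(C)[S@@](=O)N(CC=C)[C@@H](CC=C)c1c(OCc2ccccc2)cc(OCOC)cc1OCc1ccccc1
F7 | step 4 | (2S)-2-[2,6-bis(benzyloxy)-4-(methoxymethoxy)phenyl]-1-[(R)-2-methylpropane-2-sulfinyl]-1,2,3,6-tetrahydropyridine | CC(C)(C)[S@@](=O)N1CC=CC[C@H]1c1c(OCc2ccccc2)cc(OCOC)cc1OCc1ccccc1
F8 | step 8 | tert-butyl (2S)-2-[(2S)-5,7-bis(benzyloxy)-2-[4-(benzyloxy)phenyl]-4-hydroxy-4-methoxy-3,4-dihydro-2H-chromen-6-yl]piperidine-1-carboxylate | CC(C)(C)OC(=O)N1CCCC[C@H]1c1c(OCc3ccccc3)cc2c(c1OCc1ccccc1)C(O)(OC)C[C@@H](c1ccc(OCc3ccccc3)cc1)O2
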